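The earlier runs and the new flask come from a simulation with constants of no real substance; scatter was added.

A one-step world, with dissolved Q going to X through G and nowhere else, puts the whole charge into X. That is the ceiling of the scale, and the real plateaus stand far below it.

| setting | east | south | flask |
|---|---|---|---|
| E | 1.8 M | 1.8 M | 1.8 M |
| G | 5.6 mM | 8.8 mM | 4.0 mM |
| remark | run made earlier | run made earlier |  |
| time |  |  | 40 min |

| east: time / min | east: X / % | south: time / min | south: X / % |
|---|---|---|---|
| 3.00 | 5.3 | 4.00 | 8.8 |
| 10.0 | 17.2 | 6.00 | 13.4 |
| 15.0 | 24.3 | 10.0 | 22.3 |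
| 25.0 | 36.0 | 20.0 | 38.7 |
| 40.0 | 40.8 | 30.0 | 51.0 |
| 50.0 | 41.2 | 50.0 | 50.9 |

(scatter of a reading: 0.3 percentage points)

- amount of X at 40 min, in percent of the E charged
- the change that raises the amount of X at 40 min, in percent of the E charged most ("none" if none brings more than 2 percentage points) (delta / eta / epsilon / none)
- amount of X at 40 min, in percent of the E charged, after epsilon

- delta: doubling the dissolution coefficient of E, all else as stated
- eta: doubling the amount of G, all else as stated
- epsilon: doubling the solubility of E, all else as stated

In both runs X stops rising: the east run at 40.0 min is within 0.4 percentage points of its plateau, so the flask, read at the same time, is taken on its plateau, the selectivity Y. Its zero is the even split. The even-split amount of G is the amount at which X takes as much of the charge as all competitors together: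

G_e = G(1 − Y)/Y: east 7.99 mM, south 8.49 mM

Then Y = G/(G + G_e). My bracket for the flask:

above, the east plateau: 41.2 %, since the south run's higher G gives more X

below, east scaled in proportion to G: 29.4 %

tightened with G_e: 32.0 % to 33.4 %

Doubling G gives about 50.0 % by this reckoning.

The forecast says 34 %, eta and 30 %, on the ground “More G gives about 48%, so eta is best”. Its 34 % lies inside the wide bracket, slightly above the tight one.

The flask gives 33.4 %, at the upper edge, and its own G_e is 7.97 mM. The best change is eta, worth 16 points, and after epsilon X stands at 33.4 %.

    Q + G → G + X (k = 2.63 /M/s)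
    Q → J (k = 0.00628 /s)
    E ⇌ Q, rate k3*(cs3 - [Q]) while solid is left; crystals form when [Q] > cs3 (solubility = 0.220 M, k = 0.00542 /s)
    2 Q → D (k = 8.51 × 10⁻⁷ /M/s)
    Q + X → Z (k = 0.0106 /M/s)

The step from two Q to D moves nothing here, with D at 0 %. The neighbouring flask with 0.010 M of G reckons to 54.1 % to 55.6 % by the same two values of G_e, and it gives 54.2 %, at the lower edge. In that neighbouring flask E stands at 0 % at the end, and X, at 54.2 %, holds more of the charge than Z at 29.3 %.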